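**Strategy.** The route rests on closing ring B (C5–C10, labdane numbering) last, through the C9–C10 bond, by a cation–olefin cyclisation launched from a temporary lactone. It exploits the cis-1,3-diaxial pair on ring A, the C19 carboxyl on C4 and the C20 methyl on C10: the carboxyl is first tied to C10 as a bridged γ-lactone. Lewis-acid ionisation of that C10–O bond frees the acid and lets the (E)-C8=C9 olefin attack C10 anti to it, while the C13 ketone oxygen caps C8 as a dihydropyran, later hydrolysed to the 8α-alcohol; C8, C9 and C10 are set in one operation. The precursor is a bridged lactone on ring A, made by an enantioselective Diels–Alder reaction, with an acyclic keto-olefin chain.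

Key step: step 10

Remarks. Labdane numbering is used: ring A = C1–C5 and C10; ring B = C5–C10; C17 is the methyl on C8, C18 the methyl and C19 the carboxyl on C4, C20 the methyl on C10; the side chain is C11–C16. TBDPS = tert-butyldiphenylsilyl.
Assumption: the (S)-configured oxazaborolidinium catalyst of step 6 is taken to direct the diene to the Re face of C-2 of methacrolein, the sense known for 2-substituted acroleins; its mirror image is equally available.

**Step 1**
Reactants: 1 methyl (R)-2,3-dihydroxypropanoate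
Product: 2 methyl (R)-2,3-bis(TBDPS-oxy)propanoate
Conditions: TBDPSCl (2.4 equiv), imidazole, DMAP (cat.), DMF, rt → 40 °C
Reagents that add atoms: tert-butyldiphenylsilyl chloride, CC(C)(C)[Si](Cl)(c1ccccc1)c1ccccc1
Why: Silyl ether formation: the imidazole/DMAP-activated silyl chloride caps both hydroxyls, and the stereocentre (the future C14) is not touched.

**Step 2**
Reactants: 2 methyl (R)-2,3-bis(TBDPS-oxy)propanoate
Product: 4 (R)-3,4-bis(TBDPS-oxy)butan-2-one, via Weinreb amide 3 (not isolated)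
Conditions: MeNHOMe·HCl, i-PrMgCl, THF, −20 °C; then MeMgBr, 0 °C
Reagents that add atoms: methylmagnesium bromide, C[Mg]Br (methyl of 4); N,O-dimethylhydroxylamine hydrochloride, CNOC.Cl (kept only in intermediate 3)
Why: One-pot Weinreb ketone synthesis: the magnesium amide turns the ester into the N-methoxy-N-methyl amide, whose chelated adduct with MeMgBr stops at the methyl ketone, and the non-enolising conditions keep the α-silyloxy stereocentre.

**Step 3**
Reactants: 4 (R)-3,4-bis(TBDPS-oxy)butan-2-one; 5 geranyl bromide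
Product: 7 (2R,6E)-1,2-bis(TBDPS-oxy)-7,11-dimethyldodeca-6,10-dien-3-one, via lithium enolate 6 (not isolated)
Conditions: LiN(i-Pr)2, THF, −78 °C; then 5, DMPU, −78 → −30 °C
Reagents that add atoms: none
Why: Kinetic enolate alkylation: the base removes a proton from the unhindered methyl group and the lithium enolate displaces the primary allylic bromide by SN2 with the E olefin intact, while the hindered C–H next to the silyloxy group is not deprotonated, so the stereocentre is kept.

**Step 4**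
Reactants: 7 (2R,6E)-1,2-bis(TBDPS-oxy)-7,11-dimethyldodeca-6,10-dien-3-one
Product: 9 (2E,6E,11R)-11,12-bis(TBDPS-oxy)-2,6-dimethyl-10-oxododeca-2,6-dienal, via allylic alcohol 8 (not isolated)
Conditions: SeO2 (cat.), t-BuOOH, salicylic acid (cat.), CH2Cl2, rt; filter; then MnO2, CH2Cl2, rt
Reagents that add atoms: selenium dioxide, O=[Se]=O (oxygen atom; re-oxidised by tert-butyl hydroperoxide, CC(C)(C)OO)
Why: Riley allylic oxidation (ene reaction, then [2,3]-sigmatropic shift) should attack the E-methyl of the terminal, most electron-rich trisubstituted olefin, and MnO2 then oxidises only the allylic alcohol to the enal.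

**Step 5**
Reactants: 9 (2E,6E,11R)-11,12-bis(TBDPS-oxy)-2,6-dimethyl-10-oxododeca-2,6-dienal
Product: 10 (2R,6E,10E)-1,2-bis(TBDPS-oxy)-7,11-dimethyltrideca-6,10,12-trien-3-one
Conditions: Ph3PCH3Br, KN(SiMe3)2 (1.05 equiv), THF, −78 → 0 °C
Reagents that add atoms: methylenetriphenylphosphorane, C=P(c1ccccc1)(c1ccccc1)c1ccccc1
Why: Wittig methylenation: at low temperature the unstabilised ylide adds to the aldehyde far faster than to the hindered α-silyloxy ketone, giving the (E)-1,3-diene without touching the olefin geometry.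

**Step 6**
Reactants: 10 (2R,6E,10E)-1,2-bis(TBDPS-oxy)-7,11-dimethyltrideca-6,10,12-trien-3-one; 11 methacrolein
Product: 12 (1S,2R)-2-[(3E,8R)-8,9-bis(TBDPS-oxy)-3-methyl-7-oxonon-3-en-1-yl]-1,3-dimethylcyclohex-3-ene-1-carbaldehyde
Conditions: (S)-1-(2-methylphenyl)-3,3-diphenyltetrahydro-1H,3H-pyrrolo[1,2-c][1,3,2]oxazaborole·HNTf2 (20 mol%), 11 (5 equiv), CH2Cl2, −78 → −40 °C
Reagents that add atoms: none
Why: Enantioselective Diels–Alder reaction under chiral oxazaborolidinium catalysis: the bound s-trans methacrolein is attacked on the Re face of C-2 (sets C4 as S), the unsubstituted diene terminus bonds to the β-carbon so that the formyl-bearing carbon joins C5 (the terminal alkyl group outweighs the internal methyl, as in 1-vinylcyclohexene-type dienes), and the endo (formyl) transition state of the E-diene places the C5 chain cis to the formyl group (sets C5 as R).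

**Step 7**
Reactants: 12 (1S,2R)-cyclohexene carbaldehyde
Product: 13 (1S,2R)-2-[(3E,8R)-8,9-bis(TBDPS-oxy)-3-methyl-7-oxonon-3-en-1-yl]-1,3-dimethylcyclohex-3-ene-1-carboxylic acid
Conditions: NaClO2, NaH2PO4, 2-methyl-2-butene, t-BuOH/H2O, 0 °C → rt
Reagents that add atoms: sodium chlorite, [Na+].[O-]Cl=O
Why: Pinnick oxidation: chlorous acid converts the hindered aldehyde into the acid while excess 2-methyl-2-butene scavenges HOCl, so olefins, ketone and silyl ethers survive and no stereocentre is affected.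

**Step 8**
Reactants: 13 (1S,2R)-cyclohexene carboxylic acid
Product: 14 (1S,4S,5S,8S)-8-[(3E,8R)-8,9-bis(TBDPS-oxy)-3-methyl-7-oxonon-3-en-1-yl]-4-iodo-1,5-dimethyl-6-oxabicyclo[3.2.1]octan-7-one (19,10-olide with 1α-iodine)
Conditions: I2 (1.1 equiv), NaHCO3, MeCN/H2O, 0 °C, dark
Reagents that add atoms: iodine, II
Why: Iodolactonisation: the iodonium ion of the ring olefin is opened at the tertiary carbon C10 by the C19 carboxylate, which can only reach the β face (bridged cis γ-lactone, 5-exo), so C10–O is β and the iodine on C1 is trans (α); the carboxylate-assisted ring olefin should react far faster than the chain olefin.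

**Step 9**
Reactants: 14 iodolactone
Product: 15 (1S,5R,8S)-8-[(3E,8R)-8,9-bis(TBDPS-oxy)-3-methyl-7-oxonon-3-en-1-yl]-1,5-dimethyl-6-oxabicyclo[3.2.1]octan-7-one (19,10-olide)
Conditions: Bu3SnH (1.5 equiv, 0.3 M), AIBN (cat.), benzene, 80 °C
Reagents that add atoms: none
Why: Radical chain dehalogenation: at this tin hydride concentration the secondary C1 radical is reduced faster than it can cyclise onto the chain olefin or undergo an acyloxy shift, and the stereocentre at C1 disappears.

**Step 10**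
Reactants: 15 bridged lactone (19,10-olide)
Product: 17 (4S,5R,8R,9R,10S,14R)-14,15-bis(TBDPS-oxy)-8-hydroxy-13-oxo-16-norlabdan-19-oic acid, via cyclic enol ether 16 (not isolated)
Conditions: SnCl4 (1.5 equiv), CH2Cl2, −78 → −20 °C; then 1 M HCl, THF, 0 °C → rt
Reagents that add atoms: water, O
Why: Proposed new method: SnCl4 binds the lactone carbonyl and the tertiary C10–O bond heterolyses (the alkyl–oxygen cleavage by which Lewis acids cleave tert-butyl esters), giving a C10 cation whose β face stays covered by the tin carboxylate on C4; this carboxylate later takes up the proton lost from C12, so no external acid or base is needed and the chain olefin meets no proton source before it has cyclised. C9 of the (E)-C8=C9 olefin attacks C10 from the α face in a chair transition state (6-endo-trig cation–olefin closure of ring B), and the C13 carbonyl oxygen captures the C8 cation anti to the new bond through a six-membered transition state; the oxocarbenium ion loses H-12 to give dihydropyran 16, which aqueous acid opens to the hydroxy ketone. The closest known reactions are the acid-promoted cyclisations of monocyclic homofarnesyl acids and ketones to bicyclic lactones and cyclic enol ethers, and Friedel–Crafts alkylations by tertiary lactones; an olefin as partner of a lactone-derived cation is the new element. C10 is set by inversion at the departing C–O bond (C20 methyl β, cis to C19), with the equatorial C5 chain enforcing the trans ring fusion; C9 (H α) and C8 (O α, methyl β) follow from the E geometry of the olefin, the chair and the anti addition. The step needs initiation at C10 only (secured by the pre-formed lactone), oxygen capture at C8 in preference to proton loss (secured by the six-membered reach of the ketone) and retention of C14 (secured by deprotonation of the oxocarbenium ion at the unhindered C12, not at the silyloxy-bearing C14).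

**Step 11**
Reactants: 17 hydroxy keto acid
Product: 18 (4S,5R,8R,9R,10S,14S)-14,15-bis(TBDPS-oxy)-8-hydroxylabd-13(16)-en-19-oic acid
Conditions: Ph3PCH3Br, KOt-Bu (4 equiv each), THF, 0 °C → rt
Reagents that add atoms: methylenetriphenylphosphorane, C=P(c1ccccc1)(c1ccccc1)c1ccccc1
Why: Wittig methylenation: excess ylide first forms the carboxylate and the tertiary alkoxide and then methylenates the open-chain ketone to the C13=C16 olefin, while the bulky silyloxy group should disfavour enolisation toward C14, so its configuration is kept.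

**Step 12**
Reactants: 18 bis-silyl ether
Product: 19 (4S,5R,8R,9R,10S,14S)-8,14,15-trihydroxylabd-13(16)-en-19-oic acid (target)
Conditions: Bu4NF (excess), THF, rt → 40 °C; aq. NH4Cl/citric acid work-up
Reagents that add atoms: none
Why: Fluoride-mediated desilylation: both Si–O bonds are cleaved under the driving force of Si–F bond formation without affecting the olefin, the tertiary alcohol or the acid, which is returned by the mildly acidic work-up.

**Compound list**
1 | methyl (R)-2,3-dihydroxypropanoate | COC(=O)[C@H](O)CO | starting material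
2 | methyl (R)-2,3-bis(TBDPS-oxy)propanoate | COC(=O)[C@H](O[Si](c1ccccc1)(c1ccccc1)C(C)(C)C)CO[Si](c1ccccc1)(c1ccccc1)C(C)(C)C | intermediate
3 | (R)-2,3-bis(TBDPS-oxy)-N-methoxy-N-methylpropanamide (not isolated) | CON(C)C(=O)[C@H](O[Si](c1ccccc1)(c1ccccc1)C(C)(C)C)CO[Si](c1ccccc1)(c1ccccc1)C(C)(C)C | intermediate
4 | (R)-3,4-bis(TBDPS-oxy)butan-2-one | CC(=O)[C@H](O[Si](c1ccccc1)(c1ccccc1)C(C)(C)C)CO[Si](c1ccccc1)(c1ccccc1)C(C)(C)C | intermediate
5 | geranyl bromide, (2E)-1-bromo-3,7-dimethylocta-2,6-diene | CC(C)=CCC/C(C)=C/CBr | starting material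
6 | lithium (R)-3,4-bis(TBDPS-oxy)but-1-en-2-olate (not isolated) | [Li]OC(=C)[C@H](O[Si](c1ccccc1)(c1ccccc1)C(C)(C)C)CO[Si](c1ccccc1)(c1ccccc1)C(C)(C)C | intermediate
7 | (2R,6E)-1,2-bis(TBDPS-oxy)-7,11-dimethyldodeca-6,10-dien-3-one | CC(C)=CCC/C(C)=C/CCC(=O)[C@H](O[Si](c1ccccc1)(c1ccccc1)C(C)(C)C)CO[Si](c1ccccc1)(c1ccccc1)C(C)(C)C | intermediate
8 | (2R,6E,10E)-1,2-bis(TBDPS-oxy)-12-hydroxy-7,11-dimethyldodeca-6,10-dien-3-one (not isolated) | OC/C(C)=C/CC/C(C)=C/CCC(=O)[C@H](O[Si](c1ccccc1)(c1ccccc1)C(C)(C)C)CO[Si](c1ccccc1)(c1ccccc1)C(C)(C)C | intermediate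
9 | (2E,6E,11R)-11,12-bis(TBDPS-oxy)-2,6-dimethyl-10-oxododeca-2,6-dienal | O=C/C(C)=C/CC/C(C)=C/CCC(=O)[C@H](O[Si](c1ccccc1)(c1ccccc1)C(C)(C)C)CO[Si](c1ccccc1)(c1ccccc1)C(C)(C)C | intermediate
10 | (2R,6E,10E)-1,2-bis(TBDPS-oxy)-7,11-dimethyltrideca-6,10,12-trien-3-one | C=C/C(C)=C/CC/C(C)=C/CCC(=O)[C@H](O[Si](c1ccccc1)(c1ccccc1)C(C)(C)C)CO[Si](c1ccccc1)(c1ccccc1)C(C)(C)C | intermediate
11 | methacrolein (2-methylprop-2-enal) | C=C(C)C=O | starting material
12 | (1S,2R)-2-[(3E,8R)-8,9-bis(TBDPS-oxy)-3-methyl-7-oxonon-3-en-1-yl]-1,3-dimethylcyclohex-3-ene-1-carbaldehyde | O=C[C@@]1(C)CCC=C(C)[C@H]1CC/C(C)=C/CCC(=O)[C@H](O[Si](c2ccccc2)(c2ccccc2)C(C)(C)C)CO[Si](c2ccccc2)(c2ccccc2)C(C)(C)C | intermediate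
13 | (1S,2R)-2-[(3E,8R)-8,9-bis(TBDPS-oxy)-3-methyl-7-oxonon-3-en-1-yl]-1,3-dimethylcyclohex-3-ene-1-carboxylic acid | OC(=O)[C@@]1(C)CCC=C(C)[C@H]1CC/C(C)=C/CCC(=O)[C@H](O[Si](c2ccccc2)(c2ccccc2)C(C)(C)C)CO[Si](c2ccccc2)(c2ccccc2)C(C)(C)C | intermediate
14 | (1S,4S,5S,8S)-8-[(3E,8R)-8,9-bis(TBDPS-oxy)-3-methyl-7-oxonon-3-en-1-yl]-4-iodo-1,5-dimethyl-6-oxabicyclo[3.2.1]octan-7-one | O=C1O[C@]2(C)[C@@H](I)CC[C@@]1(C)[C@@H]2CC/C(C)=C/CCC(=O)[C@H](O[Si](c3ccccc3)(c3ccccc3)C(C)(C)C)CO[Si](c3ccccc3)(c3ccccc3)C(C)(C)C | intermediate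
15 | (1S,5R,8S)-8-[(3E,8R)-8,9-bis(TBDPS-oxy)-3-methyl-7-oxonon-3-en-1-yl]-1,5-dimethyl-6-oxabicyclo[3.2.1]octan-7-one | O=C1O[C@]2(C)CCC[C@@]1(C)[C@@H]2CC/C(C)=C/CCC(=O)[C@H](O[Si](c3ccccc3)(c3ccccc3)C(C)(C)C)CO[Si](c3ccccc3)(c3ccccc3)C(C)(C)C | intermediate
16 | (4S,5R,8R,9R,10S,14R)-14,15-bis(TBDPS-oxy)-8,13-epoxy-16-norlabd-12-en-19-oic acid (not isolated) | CC(C)(C)[Si](c1ccccc1)(c1ccccc1)OC[C@@H](O[Si](c1ccccc1)(c1ccccc1)C(C)(C)C)C1=CC[C@@H]2[C@@]3(C)CCC[C@](C)(C(=O)O)[C@@H]3CC[C@@]2(C)O1 | intermediate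
17 | (4S,5R,8R,9R,10S,14R)-14,15-bis(TBDPS-oxy)-8-hydroxy-13-oxo-16-norlabdan-19-oic acid | O=C(CC[C@@H]1[C@@]2(C)CCC[C@](C)(C(=O)O)[C@@H]2CC[C@@]1(C)O)[C@H](O[Si](c1ccccc1)(c1ccccc1)C(C)(C)C)CO[Si](c1ccccc1)(c1ccccc1)C(C)(C)C | intermediate
18 | (4S,5R,8R,9R,10S,14S)-14,15-bis(TBDPS-oxy)-8-hydroxylabd-13(16)-en-19-oic acid | C=C(CC[C@@H]1[C@@]2(C)CCC[C@](C)(C(=O)O)[C@@H]2CC[C@@]1(C)O)[C@H](O[Si](c1ccccc1)(c1ccccc1)C(C)(C)C)CO[Si](c1ccccc1)(c1ccccc1)C(C)(C)C | intermediate
19 | (4S,5R,8R,9R,10S,14S)-8,14,15-trihydroxylabd-13(16)-en-19-oic acid | C=C(CC[C@@H]1[C@@]2(C)CCC[C@](C)(C(=O)O)[C@@H]2CC[C@@]1(C)O)[C@H](O)CO | target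

**Total step count:** 12. **Longest linear sequence:** 12 steps (from 1; 5 and 11 enter as purchased reactants).

**Steps most likely to fail**

Step 10 (proposed new method). The lactone may fail to ionise below the temperature at which the silyl ethers or the C14 centre suffer, or the C8 cation may lose a proton instead of being captured by oxygen. The fallback uses known chemistry without the lactone relay. It sets out from acid 13, which is esterified (Me3SiCHN2, MeOH/toluene) to the seco methyl ester F1. This α-monocyclic ester is cyclised with ClSO3H in 2-nitropropane at −78 °C, the established superacid cyclisation of monocyclic homofarnesyl ketones, in which protonation of the ring olefin gives the same C10 cation. The resulting cyclic enol ether methyl ester F2 is not isolated but hydrolysed with dilute HCl to the hydroxy ketone methyl ester F3. Wittig methylenation gives the methylenated methyl ester F4, and SN2 demethylation of the hindered axial ester (LiSPr, HMPA, rt) comes back to the route at acid 18.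

Step 6. Facial selectivity may be poor, or the catalyst may be inhibited, with the bulky ketone-bearing diene 10; diastereomers that differ only at the remote C14 could not be separated. The ortho/endo preference could also erode. The fallback moves the cycloaddition before fragment union, onto a small diene whose adducts are enantiomers and can be enriched by crystallisation. It sets out from geranyl bromide 5: KOAc in DMF gives geranyl acetate F5. SeO2/t-BuOOH oxidation gives 8-hydroxygeranyl acetate F6, which MnO2 oxidises to 8-oxogeranyl acetate F7, and Wittig methylenation gives the triene acetate F8. Cycloaddition with 11 under the same catalyst gives the cyclohexene aldehyde F9, and Pinnick oxidation gives the acid F10. Iodolactonisation gives the iodolactone F11, whose enantiomeric purity is raised by recrystallisation. Bu3SnH reduction gives the lactone acetate F12, methanolysis (K2CO3, MeOH) the allylic alcohol F13, and CBr4/PPh3 the allylic bromide F14. Alkylation of lithium enolate 6 with F14 comes back to the route at lactone 15.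

Step 3. Proton transfer between enolate 6 and the product may cause polyalkylation, or the enolate may equilibrate toward C14 with epimerisation or β-elimination of silanolate. The fallback uses acetoacetate-type activation. It sets out from ester 2: crossed Claisen condensation with the lithium enolate of allyl acetate gives the β-keto allyl ester F15. Its stabilised anion (K2CO3, acetone) is mono-alkylated by 5 to the alkylated β-keto ester F16. Pd(PPh3)4 with morpholine then removes the allyl group with loss of CO2 (Tsuji–Trost-type deallylation–decarboxylation) and comes back to the route at ketone 7.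

**Further compounds**
F1 | step 10 | methyl (1S,2R)-2-[(3E,8R)-8,9-bis(TBDPS-oxy)-3-methyl-7-oxonon-3-en-1-yl]-1,3-dimethylcyclohex-3-ene-1-carboxylate | COC(=O)[C@@]1(C)CCC=C(C)[C@H]1CC/C(C)=C/CCC(=O)[C@H](O[Si](c2ccccc2)(c2ccccc2)C(C)(C)C)CO[Si](c2ccccc2)(c2ccccc2)C(C)(C)C
F2 | step 10 | methyl (4S,5R,8R,9R,10S,14R)-14,15-bis(TBDPS-oxy)-8,13-epoxy-16-norlabd-12-en-19-oate | CC(C)(C)[Si](c1ccccc1)(c1ccccc1)OC[C@@H](O[Si](c1ccccc1)(c1ccccc1)C(C)(C)C)C1=CC[C@@H]2[C@@]3(C)CCC[C@](C)(C(=O)OC)[C@@H]3CC[C@@]2(C)O1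
F3 | step 10 | methyl (4S,5R,8R,9R,10S,14R)-14,15-bis(TBDPS-oxy)-8-hydroxy-13-oxo-16-norlabdan-19-oate | O=C(CC[C@@H]1[C@@]2(C)CCC[C@](C)(C(=O)OC)[C@@H]2CC[C@@]1(C)O)[C@H](O[Si](c1ccccc1)(c1ccccc1)C(C)(C)C)CO[Si](c1ccccc1)(c1ccccc1)C(C)(C)C
F4 | step 10 | methyl (4S,5R,8R,9R,10S,14S)-14,15-bis(TBDPS-oxy)-8-hydroxylabd-13(16)-en-19-oate | C=C(CC[C@@H]1[C@@]2(C)CCC[C@](C)(C(=O)OC)[C@@H]2CC[C@@]1(C)O)[C@H](O[Si](c1ccccc1)(c1ccccc1)C(C)(C)C)CO[Si](c1ccccc1)(c1ccccc1)C(C)(C)C
F5 | step 6 | geranyl acetate | CC(C)=CCC/C(C)=C/COC(C)=O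
F6 | step 6 | (2E,6E)-8-hydroxy-3,7-dimethylocta-2,6-dien-1-yl acetate | OC/C(C)=C/CC/C(C)=C/COC(C)=O
F7 | step 6 | (2E,6E)-3,7-dimethyl-8-oxoocta-2,6-dien-1-yl acetate | O=C/C(C)=C/CC/C(C)=C/COC(C)=O
F8 | step 6 | (2E,6E)-3,7-dimethylnona-2,6,8-trien-1-yl acetate | C=C/C(C)=C/CC/C(C)=C/COC(C)=O
F9 | step 6 | (2E)-5-[(1R,6S)-6-formyl-2,6-dimethylcyclohex-2-en-1-yl]-3-methylpent-2-en-1-yl acetate | O=C[C@@]1(C)CCC=C(C)[C@H]1CC/C(C)=C/COC(C)=O
F10 | step 6 | (1S,2R)-2-[(3E)-5-acetoxy-3-methylpent-3-en-1-yl]-1,3-dimethylcyclohex-3-ene-1-carboxylic acid | OC(=O)[C@@]1(C)CCC=C(C)[C@H]1CC/C(C)=C/COC(C)=O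
F11 | step 6 | (2E)-5-[(1S,4S,5S,8S)-4-iodo-1,5-dimethyl-7-oxo-6-oxabicyclo[3.2.1]octan-8-yl]-3-methylpent-2-en-1-yl acetate | O=C1O[C@]2(C)[C@@H](I)CC[C@@]1(C)[C@@H]2CC/C(C)=C/COC(C)=O
F12 | step 6 | (2E)-5-[(1S,5R,8S)-1,5-dimethyl-7-oxo-6-oxabicyclo[3.2.1]octan-8-yl]-3-methylpent-2-en-1-yl acetate | O=C1O[C@]2(C)CCC[C@@]1(C)[C@@H]2CC/C(C)=C/COC(C)=O
F13 | step 6 | (1S,5R,8S)-8-[(3E)-5-hydroxy-3-methylpent-3-en-1-yl]-1,5-dimethyl-6-oxabicyclo[3.2.1]octan-7-one | O=C1O[C@]2(C)CCC[C@@]1(C)[C@@H]2CC/C(C)=C/CO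
F14 | step 6 | (1S,5R,8S)-8-[(3E)-5-bromo-3-methylpent-3-en-1-yl]-1,5-dimethyl-6-oxabicyclo[3.2.1]octan-7-one | O=C1O[C@]2(C)CCC[C@@]1(C)[C@@H]2CC/C(C)=C/CBr
F15 | step 3 | allyl (4R)-4,5-bis(TBDPS-oxy)-3-oxopentanoate | C=CCOC(=O)CC(=O)[C@H](O[Si](c1ccccc1)(c1ccccc1)C(C)(C)C)CO[Si](c1ccccc1)(c1ccccc1)C(C)(C)C
F16 | step 3 | allyl (4R)-4,5-bis(TBDPS-oxy)-2-[(2E)-3,7-dimethylocta-2,6-dien-1-yl]-3-oxopentanoate (both C-2 epimers) | C=CCOC(=O)C(C/C=C(C)/CCC=C(C)C)C(=O)[C@H](O[Si](c1ccccc1)(c1ccccc1)C(C)(C)C)CO[Si](c1ccccc1)(c1ccccc1)C(C)(C)C
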